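**Retrosynthetic overview**
- 22 ⇐ 21 (the 3,6-dihydro-1,2-dioxine acid) by diimide addition to the ring alkene; this sets the methyl-bearing ring carbon last.
- 21 ⇐ acyclic bis-peroxyacetal acid 15 + 2-boryl-1-silylpropene 19: both C–C bonds that tie the two-carbon unit (ring CH2 and ring CH(CH3)) to the two peroxide-bearing ring carbons are made in one flask. The 1,2-dioxane is the only ring and it is closed here.
- Enabling feature: both ring carbons bonded to the O–O bridge (the one carrying CH2CO2H and the quaternary one) are at the carbonyl oxidation level, so the C–O–O–C chain can act as a 1,4-bis(peroxycarbenium) synthon. The carboxyl of the acetic acid arm sits where it can bind boron and deliver the alkenyl group to its own acetal carbon first.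
- 15 ⇐ methyl enol ether 10 of chain ketone 8 + hydroperoxy acetal 13 (ozonolysis of dimethyl hex-3-enedioate in methanol); 19 ⇐ 1-(trimethylsilyl)propyne by borylcupration.
- 8 ⇐ (R)-citronellyl bromide by alkyl–alkyl coupling, ozonolysis, Wittig olefination and copper-catalysed asymmetric conjugate methylation.

Key step: step 11

Assumption (chemistry): the sense of induction of the Josiphos ligand in step 4 is taken as written; should a trial on the substrate show the opposite sense, the mirror-image ligand is used and nothing else changes. For the biaryl diol in step 11, the enantiomer that delivers the 3S centre is to be established by a trial on the substrate.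

**Step 1**
Reactants: 1 (R)-citronellyl bromide [(R)-8-bromo-2,6-dimethyloct-2-ene]; 2 phenethylmagnesium chloride
Product: 3 (S)-2,6-dimethyl-10-phenyldec-2-ene
Conditions: 2 (1.3 equiv), Li2CuCl4 (3 mol%), THF, −10 °C → rt
Reagents that add atoms: none
Why: Copper-catalysed alkyl–alkyl cross-coupling of a primary bromide with a primary Grignard reagent; the stereocentre of 1 is not touched and is named S in 3 only because the substituent priorities change.

**Step 2**
Reactants: 3 (S)-2,6-dimethyl-10-phenyldec-2-ene
Product: 5 (S)-4-methyl-8-phenyloctanal, via secondary ozonide 4 (not isolated)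
Conditions: O3, CH2Cl2, −78 °C (Sudan red end point); then PPh3, −78 °C → rt
Reagents that add atoms: ozone, [O-][O+]=O
Why: Ozonolysis (Criegee mechanism) of the electron-rich trisubstituted alkene should be much faster than attack on the monoalkylbenzene ring, and PPh3 reduces the ozonide to the aldehyde.

**Step 3**
Reactants: 5 (S)-4-methyl-8-phenyloctanal; 6 1-(triphenyl-λ5-phosphanylidene)propan-2-one
Product: 7 (3E,7S)-7-methyl-11-phenylundec-3-en-2-one
Conditions: 6 (1.2 equiv), toluene, 80 °C
Reagents that add atoms: none
Why: Wittig reaction of an unbranched aldehyde with a stabilised ylide, which should give the E-enone needed for the conjugate addition.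

**Step 4**
Reactants: 7 (3E,7S)-7-methyl-11-phenylundec-3-en-2-one
Product: 8 (4R,8S)-4,8-dimethyl-12-phenyldodecan-2-one
Conditions: MeMgBr (1.2 equiv), CuBr·SMe2 (5 mol%), Josiphos ligand (R)-1-[(SP)-2-(diphenylphosphino)ferrocenyl]ethyldicyclohexylphosphine (6 mol%), tBuOMe, −75 °C; aq. NH4Cl
Reagents that add atoms: methylmagnesium bromide, C[Mg]Br
Why: Copper-catalysed asymmetric conjugate addition of a Grignard reagent to a linear E-enone; the Josiphos–copper complex selects the enone face (catalyst control, the existing stereocentre being four carbons away) and sets the 4R methyl centre.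

**Step 5**
Reactants: 8 (4R,8S)-4,8-dimethyl-12-phenyldodecan-2-one
Product: 10 (4R,8S)-2-methoxy-4,8-dimethyl-12-phenyldodec-1-ene, via dimethyl ketal 9 (not isolated)
Conditions: HC(OMe)3 (neat), TsOH·H2O (1 mol%), rt; evaporate; then TMSOTf (1.1 equiv), iPr2NEt (1.3 equiv), CH2Cl2, −20 °C → rt; aq. NaHCO3
Reagents that add atoms: trimethyl orthoformate, COC(OC)OC
Why: Acid-catalysed ketalisation followed by TMSOTf/amine-induced loss of methanol from the ketal should give mainly the less substituted enol ether; the internal regioisomers that may accompany it lead to the same oxocarbenium ion in step 7.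

**Step 6**
Reactants: 11 dimethyl (E)-hex-3-enedioate
Product: 13 methyl 3-hydroperoxy-3-methoxypropanoate, via carbonyl oxide 12 (not isolated)
Conditions: O3, CH2Cl2/MeOH (4:1), NaHCO3, −78 °C; N2 purge; cold chromatography
Reagents that add atoms: ozone, [O-][O+]=O; methanol, CO
Why: Ozonolysis in methanol (Criegee mechanism): the carbonyl oxide from the symmetrical alkene is trapped by methanol as the α-methoxy hydroperoxide, which already holds the O–O bond and the future CH2CO2H arm.

**Step 7**
Reactants: 10 (4R,8S)-2-methoxy-4,8-dimethyl-12-phenyldodec-1-ene; 13 methyl 3-hydroperoxy-3-methoxypropanoate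
Product: 14 methyl 3-methoxy-3-{[(4R,8S)-2-methoxy-4,8-dimethyl-12-phenyldodecan-2-yl]peroxy}propanoate
Conditions: PPTS (5 mol%), CH2Cl2, 0 °C
Reagents that add atoms: none
Why: Acid-catalysed Markovnikov addition of the hydroperoxide O–H to the enol ether (peroxyketalisation through the tertiary oxocarbenium ion); the two acetal centres form as mixtures, which does not matter because both are ionised in step 11.

**Step 8**
Reactants: 14 methyl 3-methoxy-3-{[(4R,8S)-2-methoxy-4,8-dimethyl-12-phenyldodecan-2-yl]peroxy}propanoate
Product: 15 3-methoxy-3-{[(4R,8S)-2-methoxy-4,8-dimethyl-12-phenyldodecan-2-yl]peroxy}propanoic acid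
Conditions: LiOH·H2O (1.5 equiv), THF/H2O (3:1), 0 °C; AcOH to pH 5, cold extraction, used at once
Reagents that add atoms: lithium hydroxide, [Li+].[OH-]
Why: Saponification of the methyl ester; both peroxyacetal centres are stable to base, and at 0 °C hydrolysis should outrun β-elimination from the ester enolate.

**Step 9**
Reactants: 16 1-(trimethylsilyl)propyne; 17 bis(pinacolato)diboron
Product: 18 (Z)-trimethyl[2-(4,4,5,5-tetramethyl-1,3,2-dioxaborolan-2-yl)prop-1-en-1-yl]silane
Conditions: CuCl (5 mol%), Xantphos (5 mol%), NaOtBu (10 mol%), MeOH (2 equiv), THF, rt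
Reagents that add atoms: none
Why: Copper-catalysed protoboration of an internal alkyne (syn borylcupration, then protonation of the C–Cu bond by methanol); copper should go to the silicon-bearing carbon and boron to the less hindered methyl-bearing carbon, so boron and silicon end up trans across the alkene.

**Step 10**
Reactants: 18 (Z)-trimethyl[2-(4,4,5,5-tetramethyl-1,3,2-dioxaborolan-2-yl)prop-1-en-1-yl]silane
Product: 19 (Z)-[1-(trimethylsilyl)prop-1-en-2-yl]boronic acid
Conditions: NaIO4 (3 equiv), NH4OAc (3 equiv), acetone/H2O (1:1), rt
Reagents that add atoms: water, O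
Why: Oxidative deprotection of a pinacol boronate: periodate cleaves the pinacol released by hydrolysis and frees the boronic acid, which unlike the pinacol ester can exchange onto a carboxyl group and a diol; the vinylsilane is inert.

**Step 11**
Reactants: 15 3-methoxy-3-{[(4R,8S)-2-methoxy-4,8-dimethyl-12-phenyldodecan-2-yl]peroxy}propanoic acid; 19 (Z)-[1-(trimethylsilyl)prop-1-en-2-yl]boronic acid
Product: 21 2-[(3S,6R)-6-[(2R,6S)-2,6-dimethyl-10-phenyldecyl]-4,6-dimethyl-3,6-dihydro-1,2-dioxin-3-yl]acetic acid, via allylic peroxide 20 (not isolated)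
Conditions: one flask: 19 (1.3 equiv), the appropriate enantiomer of 3,3′-dibromo-1,1′-bi-2-naphthol (20 mol%), 4 Å MS, CH2Cl2, −20 → 0 °C; then 2,6-di-tert-butyl-4-methylpyridine (3 equiv), TMSOTf (2.5 equiv), −78 → −40 °C; aq. NaHCO3, then pH 4 buffer
Reagents that add atoms: none
Why: Proposed new method: acid 15 and boronic acid 19 condense (with the biaryl diol on boron) to an acyloxyborane whose boron sits in a six-membered chelate with the methoxy group on the acetal carbon next to the CH2CO2H arm, abstracts it and, as the resulting tetracoordinate boronate, passes its alkenyl carbon (the methyl-bearing one, ipso to boron, with retention of alkene geometry) to the secondary peroxycarbenium ion through a six-membered chair to give 20, while the ketone-derived ketal has no boron within reach and is left alone at this temperature. TMSOTf then ionises that ketal and the tertiary peroxycarbenium ion is captured by the vinylsilane through its CH(SiMe3) carbon in a 6-endo-trig Prins-type cation–olefin closure (Markovnikov, tertiary cation at the methyl-bearing carbon), after which loss of the silyl group from the neighbouring carbon fixes the ring alkene between the two carbons of the unit; a lactone from reversible capture of the cation by the carboxyl arm would re-ionise under TMSOTf and drain the same way. The closest known reaction types are the Petasis borono-Mannich reaction with its diol-catalysed asymmetric versions and Lewis acid additions of alkenylboronates to oxocarbenium ions for the first bond, and Lewis acid additions of π-nucleophiles to peroxycarbenium ions and vinylsilane-terminated oxocarbenium cyclisations to 3,6-dihydro-2H-pyrans for the second. The centre bearing the acetic acid arm (3S) is set by the boron-bound chiral diol in the chair transfer (reagent control, the chain stereocentres being too remote), and the quaternary centre (6R) by a chair-like closure in which the arm is pseudoaxial to avoid A(1,2) strain with the ring methyl and the larger alkyl chain lies anti to the O–O bond of the E-configured peroxycarbenium ion and hence equatorial, which puts arm and chain cis. The step needs the acetal carbon to react before the ketal carbon and each alkene carbon to bond only its own partner: the first is secured by the carboxyl-bound boron (directed ionisation and delivery), the second by ipso transfer at boron and by the silicon-marked position of the final alkene.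

**Step 12**
Reactants: 21 2-[(3S,6R)-6-[(2R,6S)-2,6-dimethyl-10-phenyldecyl]-4,6-dimethyl-3,6-dihydro-1,2-dioxin-3-yl]acetic acid
Product: 22 2-[(3S,4S,6R)-6-[(2R,6S)-2,6-dimethyl-10-phenyldecyl]-4,6-dimethyl-1,2-dioxan-3-yl]acetic acid
Conditions: potassium azodicarboxylate KO2CN=NCO2K (15 equiv, in portions), AcOH (30 equiv), MeOH/CH2Cl2, 0 °C → rt
Reagents that add atoms: none
Why: Diimide reduction: concerted syn transfer of two hydrogens spares the O–O bond and should come from the ring face opposite to the cis-disposed acetic acid arm and alkyl chain (only the quaternary methyl lies on that face), which places the new methyl group cis to the arm and sets the last ring stereocentre as 4S.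

**Compound list**
1 | (R)-citronellyl bromide, (R)-8-bromo-2,6-dimethyloct-2-ene | C[C@@H](CCBr)CCC=C(C)C | starting material
2 | phenethylmagnesium chloride | Cl[Mg]CCc1ccccc1 | starting material
3 | (S)-2,6-dimethyl-10-phenyldec-2-ene | C[C@@H](CCCCc1ccccc1)CCC=C(C)C | intermediate
4 | 3,3-dimethyl-5-[(3S)-3-methyl-7-phenylheptyl]-1,2,4-trioxolane (secondary ozonide, epimers at the ring CH) | CC1(C)OOC(CC[C@@H](C)CCCCc2ccccc2)O1 | intermediate
5 | (S)-4-methyl-8-phenyloctanal | C[C@@H](CCCCc1ccccc1)CCC=O | intermediate
6 | 1-(triphenyl-λ5-phosphanylidene)propan-2-one | CC(=O)C=P(c1ccccc1)(c1ccccc1)c1ccccc1 | starting material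
7 | (3E,7S)-7-methyl-11-phenylundec-3-en-2-one | C[C@@H](CCCCc1ccccc1)CC/C=C/C(C)=O | intermediate
8 | (4R,8S)-4,8-dimethyl-12-phenyldodecan-2-one | C[C@@H](CCCCc1ccccc1)CCC[C@@H](C)CC(C)=O | intermediate
9 | (4R,8S)-2,2-dimethoxy-4,8-dimethyl-12-phenyldodecane | C[C@@H](CCCCc1ccccc1)CCC[C@@H](C)CC(C)(OC)OC | intermediate
10 | (4R,8S)-2-methoxy-4,8-dimethyl-12-phenyldodec-1-ene (main regioisomer) | C[C@@H](CCCCc1ccccc1)CCC[C@@H](C)CC(=C)OC | intermediate
11 | dimethyl (E)-hex-3-enedioate | COC(=O)C/C=C/CC(=O)OC | starting material
12 | methyl 3-oxopropanoate O-oxide (carbonyl oxide) | COC(=O)CC=[O+][O-] | intermediate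
13 | methyl 3-hydroperoxy-3-methoxypropanoate (racemic) | COC(=O)CC(OC)OO | intermediate
14 | methyl 3-methoxy-3-{[(4R,8S)-2-methoxy-4,8-dimethyl-12-phenyldodecan-2-yl]peroxy}propanoate (epimers at both acetal carbons) | C[C@@H](CCCCc1ccccc1)CCC[C@@H](C)CC(C)(OC)OOC(OC)CC(=O)OC | intermediate
15 | 3-methoxy-3-{[(4R,8S)-2-methoxy-4,8-dimethyl-12-phenyldodecan-2-yl]peroxy}propanoic acid (epimers at both acetal carbons) | C[C@@H](CCCCc1ccccc1)CCC[C@@H](C)CC(C)(OC)OOC(OC)CC(=O)O | intermediate
16 | 1-(trimethylsilyl)propyne | CC#C[Si](C)(C)C | starting material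
17 | bis(pinacolato)diboron | CC1(C)OB(OC1(C)C)B1OC(C)(C)C(C)(C)O1 | starting material
18 | (Z)-trimethyl[2-(4,4,5,5-tetramethyl-1,3,2-dioxaborolan-2-yl)prop-1-en-1-yl]silane | C/C(B1OC(C)(C)C(C)(C)O1)=C\[Si](C)(C)C | intermediate
19 | (Z)-[1-(trimethylsilyl)prop-1-en-2-yl]boronic acid | C/C(B(O)O)=C\[Si](C)(C)C | intermediate
20 | (3S,4E)-3-{[(4R,8S)-2-methoxy-4,8-dimethyl-12-phenyldodecan-2-yl]peroxy}-4-methyl-5-(trimethylsilyl)pent-4-enoic acid (epimers at the ketal carbon) | C[C@@H](CCCCc1ccccc1)CCC[C@@H](C)CC(C)(OC)OO[C@@H](CC(=O)O)/C(C)=C/[Si](C)(C)C | intermediate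
21 | 2-[(3S,6R)-6-[(2R,6S)-2,6-dimethyl-10-phenyldecyl]-4,6-dimethyl-3,6-dihydro-1,2-dioxin-3-yl]acetic acid | C[C@@H](CCCCc1ccccc1)CCC[C@@H](C)C[C@]1(C)C=C(C)[C@H](CC(=O)O)OO1 | intermediate
22 | 2-[(3S,4S,6R)-6-[(2R,6S)-2,6-dimethyl-10-phenyldecyl]-4,6-dimethyl-1,2-dioxan-3-yl]acetic acid (CNP0189478.1) | C[C@@H](CCCCc1ccccc1)CCC[C@@H](C)C[C@]1(C)C[C@H](C)[C@H](CC(=O)O)OO1 | target

**Step count**
Total steps: 12. Longest linear sequence: 9 steps (1, 2, 3, 4, 5, 7, 8, 11, 12); steps 6, 9 and 10 make the two small partners.

**Steps most likely to fail**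

1. Step 11 (proposed new method). Three processes may defeat it. The tertiary ketal may ionise before the alkenyl group has been transferred, which would bring the alkenyl group to the wrong carbon or destroy the ketal. The diol may give poor facial control in the boron-to-carbon transfer. The ring closure may discriminate poorly between methyl and the alkyl chain at the quaternary centre. The fallback is known chemistry, sets out from ketone 8 and comes back at 22. (R)-3-Bromo-2-methylpropan-1-ol and PPh3 would give [(2R)-3-hydroxy-2-methylpropyl]triphenylphosphonium bromide F1, which carries the ring methyl centre from the chiral pool. Wittig reaction of its ylide (2 equiv KHMDS) with 8 would give (2S,6R,10S)-2,4,6,10-tetramethyl-14-phenyltetradec-3-en-1-ol F2. Dess–Martin periodinane would give (2S,6R,10S)-2,4,6,10-tetramethyl-14-phenyltetradec-3-enal F3, and methyl (triphenylphosphoranylidene)acetate would give methyl (2E,4R,8R,12S)-4,6,8,12-tetramethyl-16-phenylhexadeca-2,5-dienoate F4. Mukaiyama–Isayama peroxidation (Co(acac)2, O2, Et3SiH), which attacks only the electron-rich trisubstituted alkene, would give methyl (2E,4S,8R,12S)-4,6,8,12-tetramethyl-16-phenyl-6-[(triethylsilyl)peroxy]hexadec-2-enoate F5. Desilylation (HF·pyridine) and intramolecular oxa-Michael addition of the hydroperoxide (Et2NH, CF3CH2OH) would give methyl 2-[(3S,4S,6R)-6-[(2R,6S)-2,6-dimethyl-10-phenyldecyl]-4,6-dimethyl-1,2-dioxan-3-yl]acetate F6. This closure is not selective at the quaternary centre, so F6 would have to be separated from its epimers by chromatography; LiOH at 0 °C would then give 22.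

2. Step 12. Hydrogen transfer to a trisubstituted ring alkene may be slow, the reagent may leak to the face that carries the arm and the chain, and forcing the reaction may start to reduce the O–O bond. The fallback sets out from 21 and comes back at 22. It changes the hydrogen source and the mechanism from a concerted transfer by a transient reagent to chemisorption on a metal surface: H2 (1 atm), PtO2, EtOAc, 0 °C, short contact time, with the alkene adsorbing on its less hindered face. No new compound is made (F0).

3. Step 7. The acid may cause exchange instead of addition: loss of methanol from the hydroperoxy acetal, hydrolysis of the enol ether, or double addition to a bis-peroxyketal. The fallback reverses the roles of the partners, sets out from ketone 8 and comes back at 14. Wittig methylenation (Ph3P=CH2) would give (4R,8S)-2,4,8-trimethyl-12-phenyldodec-1-ene F7, and ozonolysis in CH2Cl2/MeOH would give (4R,8S)-2-hydroperoxy-2-methoxy-4,8-dimethyl-12-phenyldodecane F8. This hydroperoxide would be O-alkylated under silver assistance (Ag2O, CH2Cl2, 0 °C) with methyl 3-chloro-3-methoxypropanoate F9, made from commercial methyl 3,3-dimethoxypropanoate and acetyl chloride, to give 14.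

**Further compounds**
F1 | step 11 | [(2R)-3-hydroxy-2-methylpropyl]triphenylphosphonium bromide | OC[C@@H](C)C[P+](c1ccccc1)(c1ccccc1)c1ccccc1.[Br-]
F2 | step 11 | (2S,6R,10S)-2,4,6,10-tetramethyl-14-phenyltetradec-3-en-1-ol (E/Z mixture) | C[C@@H](CCCCc1ccccc1)CCC[C@@H](C)CC(C)=C[C@H](C)CO
F3 | step 11 | (2S,6R,10S)-2,4,6,10-tetramethyl-14-phenyltetradec-3-enal (E/Z mixture) | C[C@@H](CCCCc1ccccc1)CCC[C@@H](C)CC(C)=C[C@H](C)C=O
F4 | step 11 | methyl (2E,4R,8R,12S)-4,6,8,12-tetramethyl-16-phenylhexadeca-2,5-dienoate (E/Z mixture at the 5-ene) | C[C@@H](CCCCc1ccccc1)CCC[C@@H](C)CC(C)=C[C@H](C)/C=C/C(=O)OC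
F5 | step 11 | methyl (2E,4S,8R,12S)-4,6,8,12-tetramethyl-16-phenyl-6-[(triethylsilyl)peroxy]hexadec-2-enoate (both epimers at the peroxide carbon) | C[C@@H](CCCCc1ccccc1)CCC[C@@H](C)CC(C)(OO[Si](CC)(CC)CC)C[C@H](C)/C=C/C(=O)OC
F6 | step 11 | methyl 2-[(3S,4S,6R)-6-[(2R,6S)-2,6-dimethyl-10-phenyldecyl]-4,6-dimethyl-1,2-dioxan-3-yl]acetate | C[C@@H](CCCCc1ccccc1)CCC[C@@H](C)C[C@]1(C)C[C@H](C)[C@H](CC(=O)OC)OO1
F0 | step 12 | none | none
F7 | step 7 | (4R,8S)-2,4,8-trimethyl-12-phenyldodec-1-ene | C[C@@H](CCCCc1ccccc1)CCC[C@@H](C)CC(C)=C
F8 | step 7 | (4R,8S)-2-hydroperoxy-2-methoxy-4,8-dimethyl-12-phenyldodecane (epimers at the ketal carbon) | C[C@@H](CCCCc1ccccc1)CCC[C@@H](C)CC(C)(OC)OO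
F9 | step 7 | methyl 3-chloro-3-methoxypropanoate | COC(=O)CC(Cl)OC
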